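Squamatic acid is disconnected at the C1–C6 bond of ring A, the methoxy ring, while the depside ester to O4' of ring B (the 3-methylorsellinate ring) stays in place. Ring A alternates: the oxygen-bearing C2 and C4 sit between the carbon-bearing C1, C3 and C6, so it unfolds into a linear chain in which C1 is a doubly activated methylene and C6 a methyl ketone. One operation, a base-mediated aldol condensation, joins C1 to C6, closes ring A and aromatizes it. The precursor is the 3,7-dioxooct-4-enoate aryl ester of the ring B phenol, with the C4 oxygen already a methyl enol ether and both carboxyls masked as tert-butyl esters.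

Key step: step 6

Remark on numbering: ring A is C1 (carries the depside carbonyl), C2 (OH), C3 (CO2H), C4 (OMe), C5 (H), C6 (CH3), and the open chain keeps these numbers. Ring B atoms are primed, with C1' carrying the carboxyl and O4' the depside oxygen.

Remark on tautomers: compounds 7, 11 and 12 are push-pull enol ethers that equilibrate with their keto and enol tautomers and about the C3=C4 bond. They are drawn as the Z enol ether with C5 and C2 on the same side, the form that can close.

Remark on the esters: both carboxyls are carried as tert-butyl esters. An unhindered alkyl ester on C3 could be attacked by the C6 enol(ate) oxygen, a six-membered lactonization to a 4-methoxy-6-methyl-2-pyranone that the methyl cap on O4 does not prevent. The tert-butyl ester closes that path in steps 2 and 6, and both esters fall in one acidolysis.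

Step 1
Reactants: 1 2,2,6-trimethyl-4H-1,3-dioxin-4-one; 2 di-tert-butyl dicarbonate
Product: 4 tert-butyl 2-(2,2-dimethyl-4-oxo-4H-1,3-dioxin-6-yl)acetate, via lithium dienolate 3 (not isolated)
Conditions: 1 (2 equiv), LiN(SiMe3)2 (2 equiv), THF, −78 °C; then 2 (1 equiv), −78 to −30 °C; aq. NH4Cl
Reagents that add atoms: none
Why: Vinylogous Claisen-type C-acylation, in which lithium dienolate 3 reacts at its exocyclic γ-carbon with the dicarbonate, and the excess dienolate takes up the more acidic proton of the product so that a second acylation is avoided.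

Step 2
Reactants: 4 tert-butyl 2-(2,2-dimethyl-4-oxo-4H-1,3-dioxin-6-yl)acetate; 5 4,4-dimethoxybut-3-en-2-one
Product: 7 tert-butyl (2Z)-2-(2,2-dimethyl-4-oxo-4H-1,3-dioxin-6-yl)-3-methoxy-5-oxohex-2-enoate, via sodium enolate 6 (not isolated)
Conditions: NaH, THF, 0 °C; then 5, 0 °C to rt; AcOH quench
Reagents that add atoms: none
Why: Conjugate addition–elimination (vinylic substitution) of the vinylogous malonate anion 6 at the ketene acetal carbon of 5 expels methoxide, the product ends as its stabilized salt so that only one methoxy group is exchanged, and the hindered tert-butyl ester resists lactonization by the C6 enolate oxygen.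

Step 3
Reactants: 8 2,5-dimethylresorcinol
Product: 9 2,4-dihydroxy-3,6-dimethylbenzoic acid
Conditions: KHCO3, CO2 (1 atm), glycerol, 120 °C; then aq. HCl, 0 °C
Reagents that add atoms: potassium hydrogen carbonate, [K+].OC([O-])=O (its CO2 unit becomes the carboxyl group)
Why: Kolbe–Schmitt carboxylation of the electron-rich resorcinol, in which C4 and C6 are equivalent and the carbon between the hydroxyls is blocked by methyl, so that only one acid can form.

Step 4
Reactants: 9 2,4-dihydroxy-3,6-dimethylbenzoic acid
Product: 10 tert-butyl 2,4-dihydroxy-3,6-dimethylbenzoate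
Conditions: Cl3CC(=NH)OtBu, CH2Cl2/cyclohexane, rt
Reagents that add atoms: tert-butyl 2,2,2-trichloroacetimidate, CC(C)(C)OC(=N)C(Cl)(Cl)Cl
Why: Imidate esterification, in which the acidic salicylic carboxyl protonates the trichloroacetimidate and is tert-butylated by the resulting ion pair, whereas the phenols would need a Lewis acid and stay free.

Step 5
Reactants: 7 tert-butyl (2Z)-2-(2,2-dimethyl-4-oxo-4H-1,3-dioxin-6-yl)-3-methoxy-5-oxohex-2-enoate; 10 tert-butyl 2,4-dihydroxy-3,6-dimethylbenzoate
Product: 12 4-(tert-butoxycarbonyl)-3-hydroxy-2,5-dimethylphenyl (4Z)-4-(tert-butoxycarbonyl)-5-methoxy-3,7-dioxooct-4-enoate, via acylketene 11 (not isolated)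
Conditions: 7 (1.2 equiv), 10 (1.0 equiv), toluene, 100 °C, N2 sweep; concentrate, crude 12 taken on
Reagents that add atoms: none
Why: Thermal retro-hetero-Diels–Alder cleavage of the dioxinone releases acetone and acylketene 11, which is trapped by the exposed 4-hydroxyl of 10 (acylketene capture) because the 2-hydroxyl is hydrogen-bonded to the ester carbonyl and flanked on both sides, and the neutral medium leaves the enol ether and both tert-butyl esters alone.

Step 6
Reactants: 12 4-(tert-butoxycarbonyl)-3-hydroxy-2,5-dimethylphenyl (4Z)-4-(tert-butoxycarbonyl)-5-methoxy-3,7-dioxooct-4-enoate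
Product: 14 squamatic acid di-tert-butyl ester (tert-butyl 3-{[4-(tert-butoxycarbonyl)-3-hydroxy-2,5-dimethylphenoxy]carbonyl}-2-hydroxy-6-methoxy-4-methylbenzoate), via aldol adduct 13 (not isolated)
Conditions: Et3N, dry CH2Cl2, 0 °C to rt; aq. citric acid wash
Reagents that add atoms: none
Why: Triethylamine reversibly deprotonates the C1 methylene, which lies between the C2 ketone and the aryl ester carbonyl, and the enolate adds to the C6 methyl ketone to give aldol adduct 13, after which E1cB loss of water across C1–C6 and enolization of the C2 ketone give the phenol. The closest known reaction type is the amine- or carbonate-mediated cycloaromatization of 3,5,7-tricarbonyl esters obtained from dioxinone-derived acylketenes, together with the [3+3] cycloaromatizations that reach 4-methoxysalicylates through the same 5-methoxy-3,7-dioxo chain. Ring A closes in the 6-(enolendo)-exo-trig mode. The two transient stereocentres of 13 (C1 and C6) disappear on aromatization, so nothing has to be controlled. The step needs C1-to-C6 chemoselectivity: the terminal methyl is far less acidic than C1 and the C2 carbonyl is a deactivated vinylogous ester carbonyl, while the methyl cap on O4 and the tert-butyl group on the C3 ester block both conceivable pyranone lactonizations. A weak tertiary amine in a dry aprotic solvent, without chelating metal ions, disfavours Claisen attack on the aryl ester, cannot add to the enol ether or cleave the ester, and makes any E1cB loss of the aryloxide reversible and unproductive.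

Step 7
Reactants: 14 squamatic acid di-tert-butyl ester
Product: 15 squamatic acid
Conditions: TFA/CH2Cl2 (1:3), 0 °C to rt; evaporate cold
Reagents that add atoms: none
Why: Acidolysis of both tert-butyl esters by alkyl–oxygen cleavage with loss of isobutylene, which spares the aryl ester, the methyl ether and the phenols, while the short cold exposure limits protodecarboxylation and the carbonyl-deactivated, flanked ring positions resist tert-butylation.

Compound list
1 | 2,2,6-trimethyl-4H-1,3-dioxin-4-one | CC1=CC(=O)OC(C)(C)O1 | starting material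
2 | di-tert-butyl dicarbonate | CC(C)(C)OC(=O)OC(=O)OC(C)(C)C | starting material
3 | lithium 2,2-dimethyl-6-methylidene-6H-1,3-dioxin-4-olate (lithium dienolate of 1) | [Li+].[O-]C1=CC(=C)OC(C)(C)O1 | intermediate (not isolated)
4 | tert-butyl 2-(2,2-dimethyl-4-oxo-4H-1,3-dioxin-6-yl)acetate | CC(C)(C)OC(=O)CC1=CC(=O)OC(C)(C)O1 | intermediate
5 | 4,4-dimethoxybut-3-en-2-one | COC(OC)=CC(C)=O | starting material
6 | sodium enolate of 4 (sodium 1-tert-butoxy-2-(2,2-dimethyl-4-oxo-4H-1,3-dioxin-6-yl)ethen-1-olate, geometry undefined) | [Na+].[O-]C(OC(C)(C)C)=CC1=CC(=O)OC(C)(C)O1 | intermediate (not isolated)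
7 | tert-butyl (2Z)-2-(2,2-dimethyl-4-oxo-4H-1,3-dioxin-6-yl)-3-methoxy-5-oxohex-2-enoate | CC(=O)C/C(OC)=C(/C(=O)OC(C)(C)C)C1=CC(=O)OC(C)(C)O1 | intermediate
8 | 2,5-dimethylresorcinol (2,5-dimethylbenzene-1,3-diol) | Cc1cc(O)c(C)c(O)c1 | starting material
9 | 2,4-dihydroxy-3,6-dimethylbenzoic acid | Cc1cc(O)c(C)c(O)c1C(=O)O | intermediate
10 | tert-butyl 2,4-dihydroxy-3,6-dimethylbenzoate | Cc1cc(O)c(C)c(O)c1C(=O)OC(C)(C)C | intermediate
11 | tert-butyl (2Z)-3-methoxy-5-oxo-2-(3-oxoprop-2-enoyl)hex-2-enoate (acylketene) | CC(=O)C/C(OC)=C(/C(=O)OC(C)(C)C)C(=O)C=C=O | intermediate (not isolated)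
12 | 4-(tert-butoxycarbonyl)-3-hydroxy-2,5-dimethylphenyl (4Z)-4-(tert-butoxycarbonyl)-5-methoxy-3,7-dioxooct-4-enoate | CC(=O)C/C(OC)=C(/C(=O)OC(C)(C)C)C(=O)CC(=O)Oc1cc(C)c(C(=O)OC(C)(C)C)c(O)c1C | intermediate (key-step precursor)
13 | 1-[4-(tert-butoxycarbonyl)-3-hydroxy-2,5-dimethylphenyl] 3-tert-butyl 6-hydroxy-4-methoxy-6-methyl-2-oxocyclohex-3-ene-1,3-dicarboxylate (aldol adduct; C1 and C6 unassigned, diastereomer mixture) | COC1=C(C(=O)OC(C)(C)C)C(=O)C(C(=O)Oc2cc(C)c(C(=O)OC(C)(C)C)c(O)c2C)C(C)(O)C1 | intermediate (not isolated)
14 | squamatic acid di-tert-butyl ester | COc1cc(C)c(C(=O)Oc2cc(C)c(C(=O)OC(C)(C)C)c(O)c2C)c(O)c1C(=O)OC(C)(C)C | intermediate (key-step product)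
15 | squamatic acid | COc1cc(C)c(C(=O)Oc2cc(C)c(C(=O)O)c(O)c2C)c(O)c1C(=O)O | target

Total step count: 7. Longest linear sequence: 5 steps (1, 2, 5, 6, 7; the ring B branch 3, 4, 5, 6, 7 is equally long).

Steps most likely to fail

Step 6. The enolate centred on C5/C6 may compete with C1 as the nucleophile and attack the activated aryl ester carbonyl in a Claisen-type closure that expels ring B as its phenoxide, or the aldol adduct may stall before dehydration. The fallback closes ring A on an alkyl ester and makes the depside bond afterwards. It sets out from 7. Thermolysis in toluene at 100 °C in the presence of benzyl alcohol should give benzyl (4Z)-4-(tert-butoxycarbonyl)-5-methoxy-3,7-dioxooct-4-enoate F1, whose alkyl ester is no acyl donor. The same triethylamine-mediated aldol aromatization should then give 1-benzyl 3-tert-butyl 2-hydroxy-4-methoxy-6-methylbenzene-1,3-dicarboxylate F2. Hydrogenolysis (H2, Pd/C, EtOAc) should free 3-(tert-butoxycarbonyl)-2-hydroxy-4-methoxy-6-methylbenzoic acid F3, which is esterified with the 4-hydroxyl of 10 by N,N'-dicyclohexylcarbodiimide in toluene. The fallback comes back to the route at 14.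

Step 2. The hindered carbanion of 4 may add too slowly to the ketene acetal carbon, so that base-induced self-condensation of 5 or attack through the ring carbon of the dioxinone takes over. The fallback builds the enol ether by C-acylation and O-methylation and sets out from 4. Commercial 2-(2-methyl-1,3-dioxolan-2-yl)acetic acid is activated with 1,1'-carbonyldiimidazole to 1-[2-(2-methyl-1,3-dioxolan-2-yl)acetyl]imidazole F4. F4 should C-acylate the magnesium enolate of 4 (MgCl2, Et3N, MeCN) to tert-butyl 2-(2,2-dimethyl-4-oxo-4H-1,3-dioxin-6-yl)-4-(2-methyl-1,3-dioxolan-2-yl)-3-oxobutanoate F5. Its strongly acidic enol is O-methylated with trimethylsilyldiazomethane (toluene/MeOH) to tert-butyl (2Z)-2-(2,2-dimethyl-4-oxo-4H-1,3-dioxin-6-yl)-3-methoxy-4-(2-methyl-1,3-dioxolan-2-yl)but-2-enoate F6. Mild hydrolysis of the ketal (PPTS, acetone/H2O) unmasks the methyl ketone, and the fallback comes back at 7.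

Step 5. Capture of the acylketene by the electron-poor phenol may be slower than self-condensation of the ketene or its intramolecular C-acylation by the C5 enol at 100 °C. The fallback moves the acyl group through a thioester and sets out from 7. Thermolysis in toluene in the presence of 2-methylpropane-2-thiol, a far better ketene trap than the phenol, should give S-tert-butyl (4Z)-4-(tert-butoxycarbonyl)-5-methoxy-3,7-dioxooct-4-enethioate F7. Silver trifluoroacetate (AgO2CCF3) in THF at room temperature should then transfer the β-keto acyl group from sulfur to the 4-hydroxyl of 10, and the fallback comes back at 12.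

Further compounds
F1 | step 6 | benzyl (4Z)-4-(tert-butoxycarbonyl)-5-methoxy-3,7-dioxooct-4-enoate | CC(=O)C/C(OC)=C(/C(=O)OC(C)(C)C)C(=O)CC(=O)OCc1ccccc1
F2 | step 6 | 1-benzyl 3-tert-butyl 2-hydroxy-4-methoxy-6-methylbenzene-1,3-dicarboxylate | COc1cc(C)c(C(=O)OCc2ccccc2)c(O)c1C(=O)OC(C)(C)C
F3 | step 6 | 3-(tert-butoxycarbonyl)-2-hydroxy-4-methoxy-6-methylbenzoic acid | COc1cc(C)c(C(=O)O)c(O)c1C(=O)OC(C)(C)C
F4 | step 2 | 1-[2-(2-methyl-1,3-dioxolan-2-yl)acetyl]imidazole | CC1(CC(=O)n2ccnc2)OCCO1
F5 | step 2 | tert-butyl 2-(2,2-dimethyl-4-oxo-4H-1,3-dioxin-6-yl)-4-(2-methyl-1,3-dioxolan-2-yl)-3-oxobutanoate (racemic, largely enolized) | CC1(CC(=O)C(C(=O)OC(C)(C)C)C2=CC(=O)OC(C)(C)O2)OCCO1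
F6 | step 2 | tert-butyl (2Z)-2-(2,2-dimethyl-4-oxo-4H-1,3-dioxin-6-yl)-3-methoxy-4-(2-methyl-1,3-dioxolan-2-yl)but-2-enoate | CC1(C/C(OC)=C(/C(=O)OC(C)(C)C)C2=CC(=O)OC(C)(C)O2)OCCO1
F7 | step 5 | S-tert-butyl (4Z)-4-(tert-butoxycarbonyl)-5-methoxy-3,7-dioxooct-4-enethioate | CC(=O)C/C(OC)=C(/C(=O)OC(C)(C)C)C(=O)CC(=O)SC(C)(C)C
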